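**Plan**

- Retrosynthesis: the N1–C2 bond of the indolin-3-one ring is cut first by putting a carbonyl carbon back between N1 and C2. The five-membered ring thereby becomes the six-membered lactam ring of 3,3-di(indol-3-yl)quinoline-2,4-dione.
- Next, both C–indolyl bonds at that carbon are cut (double Friedel–Crafts reaction at the central C=O of quinoline-2,3,4-trione). The trione is traced through its 3-diazo derivative to 4-hydroxyquinolin-2(1H)-one.
- Forward: the benzo-fused six-membered N-ring is present from the start. Its C3 is oxidised (diazo, then C=O), both indoles are attached in one operation at this carbon, and last the six-membered ring is contracted to the five-membered one, with loss of the lactam carbon as CO2 and formation of the N–C bond.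
- Enabling feature: C2 of the indolin-3-one ring lies between N1, the C3 ketone and two indol-3-yl rings. As C3 of the quinolinedione it is a stabilised enolate leaving group for cleavage of the lactam C–C bond. After two-electron oxidation it is a 3-alkylidene-3H-indolium carbon held 5-exo to the freed aniline nitrogen.
- Stereochemistry: none. The target is achiral (C2 bears two identical indol-3-yl groups); only a transient racemic carbinol appears.

Key step: step 4

Assumption: dimethyldioxirane is used as its acetone solution, freshly made from acetone and Oxone; trione 5 may be handled as its C3 hydrate, which should react in the same way.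

**Step 1**
Reactants: 1 4-hydroxyquinolin-2(1H)-one; 2 4-acetamidobenzenesulfonyl azide (p-ABSA)
Product: 3 3-diazoquinoline-2,4(1H,3H)-dione
Conditions: p-ABSA (1.1 equiv), Et3N (1.5 equiv), MeCN, 0 °C to rt
Reagents that add atoms: 4-acetamidobenzenesulfonyl azide, CC(=O)Nc1ccc(cc1)S(=O)(=O)N=[N+]=[N-]
Why: Regitz diazo transfer to the enolised cyclic 1,3-dicarbonyl unit (C3 of the 4-hydroxy-2-quinolone) is standard for this substrate class and raises C3 to the oxidation level needed later; no stereocentre is formed.

**Step 2**
Reactants: 3 3-diazoquinoline-2,4(1H,3H)-dione; 4 dimethyldioxirane (DMDO)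
Product: 5 quinoline-2,3,4(1H)-trione
Conditions: DMDO (1.5 equiv, acetone solution), acetone, 0 °C to rt; evaporation and drying in vacuo
Reagents that add atoms: dimethyldioxirane, CC1(C)OO1
Why: oxygen-atom transfer from the dioxirane to the diazo carbon with loss of N2 is the established conversion of 2-diazo-1,3-dicarbonyl compounds into vicinal tricarbonyl compounds, and the neutral conditions avoid base-induced benzilic-type contraction of the trione; no stereocentre is formed.

**Step 3**
Reactants: 5 quinoline-2,3,4(1H)-trione; 6 1H-indole
Product: 8 3,3-di(1H-indol-3-yl)quinoline-2,4(1H,3H)-dione, via indolyl carbinol 7 (not isolated)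
Conditions: indole (2.2 equiv), p-TsOH·H2O (20 mol %), MeCN, 70 °C
Reagents that add atoms: 1H-indole, c1ccc2[nH]ccc2c1
Why: double Friedel–Crafts reaction of indole C3 at the central, most electrophilic carbonyl of the vicinal tricarbonyl (hydroxyalkylation to racemic carbinol 7, then acid-promoted SN1-type replacement of the hydroxyl by the second indole), as with isatin or ninhydrin; the carbon ends with two identical indolyl groups, so no stereocentre remains.

**Step 4**
Reactants: 8 3,3-di(1H-indol-3-yl)quinoline-2,4(1H,3H)-dione
Product: 11 2,2-di(1H-indol-3-yl)indolin-3-one, via amino ketone 9 (not isolated), via indolium cation 10 (not isolated)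
Conditions: 2 M aq KOH/EtOH (1:1), reflux, Ar; then 0 °C, AcOH to pH 7, THF, DDQ (1.05 equiv), 0 °C to rt
Reagents that add atoms: none
Why: Proposed new method: under argon, hot hydroxide should cleave the C2–C3 bond of the non-enolisable β-keto anilide 8 (retro-Claisen-type acyl cleavage from the N1 anion, with the C3 enolate, stabilised by the C4 ketone and two indol-3-yl groups, as leaving group) and expel the lactam carbon C2 as carbonate to leave amino ketone 9; after neutralisation, DDQ should abstract hydride from the doubly indol-3-yl-activated methine of 9 to give the delocalised cation 10 (a 3-alkylidene-3H-indolium ion), which the ortho amino group captures to form the N–C bond of the five-membered ring. The closest known reaction types are the aqueous-alkali decarboxylative ring contraction of 3-substituted 3-hydroxyquinoline-2,4-diones to indolin-3-ones, and the DDQ oxidation of bis(indol-3-yl)methanes to indolium ions that add nitrogen nucleophiles (oxidative α-amination of 2-aminophenyl ketones to C2-quaternary indolin-3-ones). The new ring closes 5-exo-trig onto the exocyclic C=C of 10, and this restores the aromatic indole. No stereocentre is formed, because the new quaternary carbon carries two identical indol-3-yl groups. The step needs cleavage at C2–C3 and not at C3–C4, which the vinylogous-amide deactivation of the C4 carbonyl by N1 and the better leaving group (ketone enolate against amide enolate) should secure; it also needs oxidation at the methine C–H and not at nitrogen or the indole rings, which the acyl-deactivated aniline, 1.05 equiv of DDQ at 0 °C and the exclusion of air in the alkaline stage should secure.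

**Compound list**

1 | 4-hydroxyquinolin-2(1H)-one | Oc1cc(=O)[nH]c2ccccc12 | starting material
2 | 4-acetamidobenzenesulfonyl azide (p-ABSA) | CC(=O)Nc1ccc(cc1)S(=O)(=O)N=[N+]=[N-] | starting material
3 | 3-diazoquinoline-2,4(1H,3H)-dione | O=C1Nc2ccccc2C(=O)C1=[N+]=[N-] | intermediate
4 | dimethyldioxirane (DMDO) | CC1(C)OO1 | starting material
5 | quinoline-2,3,4(1H)-trione | O=C1Nc2ccccc2C(=O)C1=O | intermediate
6 | 1H-indole | c1ccc2[nH]ccc2c1 | starting material
7 | 3-hydroxy-3-(1H-indol-3-yl)quinoline-2,4(1H,3H)-dione (racemic) | O=C1Nc2ccccc2C(=O)C1(O)c1c[nH]c2ccccc12 | intermediate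
8 | 3,3-di(1H-indol-3-yl)quinoline-2,4(1H,3H)-dione | O=C1Nc2ccccc2C(=O)C1(c1c[nH]c2ccccc12)c1c[nH]c2ccccc12 | intermediate
9 | 1-(2-aminophenyl)-2,2-di(1H-indol-3-yl)ethan-1-one | Nc1ccccc1C(=O)C(c1c[nH]c2ccccc12)c1c[nH]c2ccccc12 | intermediate
10 | 2-(2-aminophenyl)-1,1-di(1H-indol-3-yl)-2-oxoethan-1-ylium (delocalised 3-alkylidene-3H-indolium ion) | Nc1ccccc1C(=O)[C+](c1c[nH]c2ccccc12)c1c[nH]c2ccccc12 | intermediate
11 | 2,2-di(1H-indol-3-yl)indolin-3-one (2,2-bis(3'-indolyl)indoxyl) | O=C1c2ccccc2NC1(c1c[nH]c2ccccc12)c1c[nH]c2ccccc12 | target

Total step count: 4. Longest linear sequence: 4 steps (1 → 3 → 5 → 8 → 11).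

**Steps most likely to fail**

Step 4 (proposed new method). Hydroxide may attack the C4 ketone and cleave C3–C4 instead, the hindered lactam may open incompletely, or the oxidation stage may act on the indole rings or the aniline nitrogen and lead to oligomers instead of ring closure. The fallback uses known chemistry, sets out from 5 and comes back at 11. Trione 5 is treated with one equivalent of indole 6 without acid (EtOH, rt), so that addition should stop at carbinol 7, which is isolated. Heating 7 in aqueous KOH open to air is the known base-mediated decarboxylative ring contraction of 3-substituted 3-hydroxyquinoline-2,4-diones and should give 2-hydroxy-2-(1H-indol-3-yl)indolin-3-one F1. Catalytic p-TsOH in MeCN should dehydrate F1 to 2-(1H-indol-3-yl)-3H-indol-3-one F2, whose C=N bond adds indole 6 at C3 (aza-Friedel–Crafts addition to a 2-aryl-3H-indol-3-one) to give 11.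

Step 3. The second substitution may stall at carbinol 7, because ionisation of a carbinol between two carbonyl groups is slow, and more forcing acid may cause retro-addition or indole oligomerisation. The fallback sets out from 3 and comes back at 8; it also bypasses step 2. Diazo compound 3 and indole 6 with Rh2(OAc)4 (1 mol %, DCE, 60 °C) should give, by formal insertion of the acceptor/acceptor carbene into the indole C3–H bond, 4-hydroxy-3-(1H-indol-3-yl)quinolin-2(1H)-one F3. DDQ (1 equiv, THF, 0 °C) should dehydrogenate F3 to 3-(3H-indol-3-ylidene)quinoline-2,4(1H,3H)-dione F4 (E/Z mixture, geometry of no consequence, not isolated). A second indole 6 then adds to F4 in conjugate fashion (cat. TFA) to give 8.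

Step 2. Oxygen transfer to the electron-poor, sparingly soluble diazo lactam may be slow against decomposition of the dioxirane, and the trione may suffer hydrolytic ring cleavage during isolation. The fallback sets out from 1 and comes back at 5, replacing steps 1 and 2. Compound 1 is condensed with N,N-dimethylformamide dimethyl acetal (toluene, 90 °C) to give 3-[(dimethylamino)methylidene]quinoline-2,4(1H,3H)-dione F5 (E/Z mixture). Ozonolysis of F5 (CH2Cl2, −78 °C; Me2S) cleaves the enamine C=C bond and should give 5 (enaminone route to vicinal tricarbonyl compounds).

**Further compounds**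

F1 | step 4 | 2-hydroxy-2-(1H-indol-3-yl)indolin-3-one (racemic) | O=C1c2ccccc2NC1(O)c1c[nH]c2ccccc12
F2 | step 4 | 2-(1H-indol-3-yl)-3H-indol-3-one | O=C1C(=Nc2ccccc12)c1c[nH]c2ccccc12
F3 | step 3 | 4-hydroxy-3-(1H-indol-3-yl)quinolin-2(1H)-one | Oc1c(-c2c[nH]c3ccccc23)c(=O)[nH]c2ccccc12
F4 | step 3 | 3-(3H-indol-3-ylidene)quinoline-2,4(1H,3H)-dione (E/Z mixture) | O=C1Nc2ccccc2C(=O)C1=C1C=Nc2ccccc12
F5 | step 2 | 3-[(dimethylamino)methylidene]quinoline-2,4(1H,3H)-dione (E/Z mixture) | CN(C)C=C1C(=O)Nc2ccccc2C1=O
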